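The ratio of scavenger charge to substrate charge is 80.0% in both new flasks, but the ratio I watch through a run is f, the fraction of the charged substrate not yet product. The question is whether north-west, fed with scavenger and read at 20 min, ends above east, given everything at the start and read at 12 min.

| flask | substrate | scavenger | temperature | remark | time |
|---|---|---|---|---|---|
| autumn | 0.025 M | 0.040 M (fed, over 4.0 min) | 55 °C | run made earlier |  |
| spring | 0.038 M | 0.040 M (fed, over 4.0 min) | 66 °C | run made earlier |  |
| north-west | 0.050 M | 0.0400 M (fed, over 4.0 min) | 60 °C |  | 20 min |
| east | 0.050 M | 0.0400 M | 60 °C | everything together at the start | 12 min |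

- autumn (time / min: product / %): 2.50: 15; 5.00: 26; 8.00: 38; 10.0: 46; 12.0: 48; 15.0: 57
- spring (time / min: product / %): 1.33: 26; 2.00: 35; 4.00: 54; 6.00: 69; 10.0: 87; 15.0: 95

(scatter of a reading: 1.5 percentage points)

- what is said of released group includes idle adduct
- the analysis behind the earlier runs scatters by 1.5 percentage points, standard deviation
- candidate steps: substrate <-> dormant form; substrate <-> product + released group; released group -> by-product carried off; scavenger + released group -> scavenged by-product; substrate + released group <-> idle adduct

1. the flask that ends with the higher amount of product, in percent of the substrate charged, or "neither" when 2 percentage points or less lies between them (north-west / east / neither)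
2. final product, as a percentage of the substrate charged, in north-west
3. final product, as a percentage of the substrate charged, in east

I start with the main step and nothing added: substrate gives product and released group, and f = exp(−kt). The autumn run leaves f at 43.0% after 15.0 min, so k reads 0.0563 min⁻¹. The spring run leaves 13.0% after 10.0 min, so k reads 0.204 min⁻¹. Between their temperatures these readings span an activation energy of 108 kJ mol⁻¹, and that gives the apparent first-order constant at 60 °C, the rate at which ln f falls, as 0.102 min⁻¹. My first figures are therefore 87.0% product for north-west and 70.6% for east.

Next I add the scavenger, the limiting reagent of the capture. In north-west its feed of 0.0100 M min⁻¹ is faster than the initial release of 0.00511 M min⁻¹, so I leave the figure as it is for the feed. Product equal to the scavenger charge comes at 15.8 min by my reckoning, earlier than the north-west reading, so released group may stay free there towards the end. East reckons to 0.0353 M of product, less than the charge of 0.0400 M. Dormant form and idle adduct I add as no separate terms, and k stays as the two runs read it, whatever part they had in those runs.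

The forecast says north-west, with 84% for north-west and 71% for east. Its figure for north-west stands below mine and is set by judgement, noting that “the earlier runs barely constrain these steps”.

The flask gives north-west: 85.8% in north-west and 69.9% in east.

    substrate ⇌ dormant form (K = 0.250, k = 0.00220 s⁻¹, Ea = 98.0 kJ mol⁻¹, ΔH = 16.0 kJ mol⁻¹)
    substrate ⇌ product + released group (K = 0.300 M, k = 0.00210 s⁻¹, Ea = 108 kJ mol⁻¹, ΔH = −16.0 kJ mol⁻¹)
    released group → by-product carried off (k = 0.00910 s⁻¹, Ea = 103 kJ mol⁻¹)
    scavenger + released group → scavenged by-product (k = 13.0 M⁻¹ s⁻¹, Ea = 61.0 kJ mol⁻¹)
    substrate + released group ⇌ idle adduct, settled at all times (K = 50.0 M⁻¹, ΔH = −30.0 kJ mol⁻¹)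
    (constants at 60 °C)

I apply the same k to east read at 5.0 min instead of 12 min: f comes to 60.0%, so I reckon 40.0% product, and that flask gives 41.0%. What is not yet product in that earlier reading of east stands as substrate at 45.7%, dormant form at 13.0% and idle adduct at 0.401%.

The earlier runs and the new flask are simulated from invented constants; noise was put on by code.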